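Ring B is built by a chromium carbene benzannulation. It bears oxygens on B1, B2 and B4 and the chain on B6; the B1 oxygen, the only one to be arylated, lies between B2 and B6 and para to B4. A β-methoxyvinyl methoxycarbene complex, one of its CO ligands and a terminal alkyne create this pattern in one operation, forming B4–B5, B6–B1 and B1–B2, with B2 and B4 as methyl ethers and B1 as the sole free hydroxyl. The precursors are carbene complex 6 and alkyne 13, whose fourteen-methylene tether ends in a ring A that already carries the bromide needed for the later copper-mediated ring closure.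

Key step: step 6

Remark: ring A is 1,3,5-trisubstituted, with the hydroxyl, the chain and the ether oxygen on alternate carbons, and the target has no stereocentre; the enol ether geometry of 6 is erased when B2 becomes aromatic, so an E/Z mixture would serve equally; ring A is brought in as 1-bromo-3-iodo-5-methoxybenzene so that the first coupling is chemoselective, C–I before C–Br, and not statistical.

Step 1
Reactants: 1 chromium hexacarbonyl; 2 trimethylsilylacetylene
Product: 5 pentacarbonyl[1-methoxy-3-(trimethylsilyl)prop-2-ynylidene]chromium, via lithium (trimethylsilyl)acetylide 3 (not isolated), via lithium acylchromate 4 (not isolated)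
Conditions: n-BuLi, THF, −78 °C; Cr(CO)6, −78 to 0 °C; MeOTf, CH2Cl2, 0 °C
Reagents that add atoms: methyl trifluoromethanesulfonate, COS(=O)(=O)C(F)(F)F
Why: Fischer carbene synthesis, in which the lithium acetylide adds to a carbonyl ligand of Cr(CO)6 and the resulting acylchromate is O-methylated by the hard electrophile MeOTf, the standard entry to alkynyl(alkoxy)carbene complexes.

Step 2
Reactants: 5 pentacarbonyl[1-methoxy-3-(trimethylsilyl)prop-2-ynylidene]chromium
Product: 6 pentacarbonyl[(E)-1,3-dimethoxyprop-2-enylidene]chromium
Conditions: MeOH (5 equiv), NaOMe (10 mol%), THF, −20 to 0 °C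
Reagents that add atoms: methanol, CO
Why: Methoxide-catalysed conjugate (Michael-type) addition of methanol to the strongly electrophilic alkynylcarbene, with methoxide also cleaving the alkynyl C–Si bond; exchange at the carbene carbon is degenerate because that group is also methoxy, and the push–pull enol ether should settle as the E isomer.

Step 3
Reactants: 7 tetradeca-1,13-diene; 8 1-bromo-3-iodo-5-methoxybenzene
Product: 10 1-bromo-3-methoxy-5-(tetradec-13-enyl)benzene, via 9-(tetradec-13-enyl)-9-borabicyclo[3.3.1]nonane 9 (not isolated)
Conditions: 9-BBN-H (0.3 equiv per diene), THF, 0 °C to rt; then PdCl2(dppf) (3 mol%), 3 M aq NaOH, THF, rt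
Reagents that add atoms: none
Why: 9-BBN hydroborates one terminal alkene of the diene, which is used in excess, and the B-alkyl Suzuki–Miyaura coupling should occur only at C–I, which adds to zerovalent palladium far faster than C–Br at room temperature.

Step 4
Reactants: 10 1-bromo-3-methoxy-5-(tetradec-13-enyl)benzene
Product: 12 1-bromo-3-(14-iodotetradecyl)-5-methoxybenzene, via alkylzirconocene chloride 11 (not isolated)
Conditions: Cp2Zr(H)Cl, THF, rt; then I2, 0 °C
Reagents that add atoms: iodine, II
Why: Hydrozirconation of the terminal alkene places zirconium on the chain-end carbon and iodinolysis of the C–Zr bond gives the primary iodide, the aryl bromide and aryl ether being inert to Cp2Zr(H)Cl.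

Step 5
Reactants: 12 1-bromo-3-(14-iodotetradecyl)-5-methoxybenzene
Product: 13 1-bromo-3-(hexadec-15-ynyl)-5-methoxybenzene
Conditions: LiC≡CH·H2NCH2CH2NH2, DMSO, 10 °C to rt
Reagents that add atoms: lithium acetylide ethylenediamine complex, [Li]C#C.NCCN
Why: SN2 alkylation of lithium acetylide by a primary iodide in DMSO, the standard two-carbon homologation to a terminal alkyne, which leaves the aryl bromide untouched.

Step 6
Reactants: 6 pentacarbonyl[(E)-1,3-dimethoxyprop-2-enylidene]chromium; 13 1-bromo-3-(hexadec-15-ynyl)-5-methoxybenzene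
Product: 15 2-[14-(3-bromo-5-methoxyphenyl)tetradecyl]-4,6-dimethoxyphenol, via tricarbonylchromium arene complex 14 (not isolated)
Conditions: THF (degassed), 60 °C, Ar; then air, daylight, Et2O, rt
Reagents that add atoms: none
Why: Heating expels one CO ligand from 6, and the vacant site on zerovalent chromium takes up alkyne 13, which inserts into the Cr=C bond so that its CH terminus becomes B5 and is bonded to the former carbene carbon B4 while the chain-bearing carbon becomes B6. Migration of a CO ligand onto B6 then produces a chromium-complexed vinylketene in which the ketene carbon is the future B1. Six-electron electrocyclic closure of this dienylketene links B1 to B2, the methoxy-substituted end of the original vinyl group, which completes the six-membered ring B, and enolisation of the resulting cyclohexadienone delivers the phenol as its Cr(CO)3 complex 14, which air oxidation strips of the metal to give 15. The closest known reaction type is the Dötz benzannulation of alkenyl(alkoxy)carbene chromium complexes with terminal alkynes to 4-alkoxyphenols, of which β-alkoxyvinyl carbenes are an established though less used subclass. No stereocentre is formed, and the enol ether geometry of 6 disappears on aromatisation. The step needs regioselective alkyne insertion, which the steric difference between H and the long alkyl chain secures by putting the chain beside the CO-derived hydroxyl, and it needs the ring A bromide to stay intact, which holds because zerovalent chromium carbene complexes do not insert into aryl C–Br bonds at this temperature.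

Step 7
Reactants: 15 2-[14-(3-bromo-5-methoxyphenyl)tetradecyl]-4,6-dimethoxyphenol
Product: 16 tri-O-methyl ether of the target macrocycle (20-membered ring; OMe on ring A and on B2 and B4)
Conditions: CuI (50 mol%), picolinic acid (1 equiv), K3PO4, DMSO, 90 °C, Ar, syringe-pump addition (final 2 mM)
Reagents that add atoms: none
Why: Intramolecular Ullmann-type copper-catalysed diaryl ether formation between the B1 phenoxide, the only free hydroxyl, and the ring A bromide, with a ligand suited to ortho-disubstituted phenols and slow addition so that closure of the 20-membered ring should outrun oligomerisation.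

Step 8
Reactants: 16 tri-O-methyl ether of the target macrocycle
Product: 17 CNP0173380.0
Conditions: BBr3 (8 equiv), CH2Cl2, −78 °C to rt; then MeOH, H2O
Reagents that add atoms: none
Why: Lewis-acid demethylation, in which BBr3 complexes each aryl methyl ether and bromide attacks the O-methyl carbon, while the diaryl ether and the saturated chain are inert.

Compound list

1 | chromium hexacarbonyl | O=C=[Cr](=C=O)(=C=O)(=C=O)(=C=O)=C=O | starting material
2 | trimethylsilylacetylene | C#C[Si](C)(C)C | starting material
3 | lithium (trimethylsilyl)acetylide | [Li]C#C[Si](C)(C)C | intermediate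
4 | lithium pentacarbonyl[1-oxido-3-(trimethylsilyl)prop-2-ynylidene]chromate (acylchromate) | [Li+].[O-]C(C#C[Si](C)(C)C)=[Cr](=C=O)(=C=O)(=C=O)(=C=O)=C=O | intermediate
5 | pentacarbonyl[1-methoxy-3-(trimethylsilyl)prop-2-ynylidene]chromium | COC(C#C[Si](C)(C)C)=[Cr](=C=O)(=C=O)(=C=O)(=C=O)=C=O | intermediate
6 | pentacarbonyl[(E)-1,3-dimethoxyprop-2-enylidene]chromium | COC(/C=C/OC)=[Cr](=C=O)(=C=O)(=C=O)(=C=O)=C=O | intermediate
7 | tetradeca-1,13-diene | C=CCCCCCCCCCCCC=C | starting material
8 | 1-bromo-3-iodo-5-methoxybenzene | COc1cc(Br)cc(I)c1 | starting material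
9 | 9-(tetradec-13-enyl)-9-borabicyclo[3.3.1]nonane | C=CCCCCCCCCCCCCB1C2CCCC1CCC2 | intermediate
10 | 1-bromo-3-methoxy-5-(tetradec-13-enyl)benzene | C=CCCCCCCCCCCCCc1cc(Br)cc(OC)c1 | intermediate
11 | chlorobis(cyclopentadienyl)[14-(3-bromo-5-methoxyphenyl)tetradecyl]zirconium | Cl[Zr+2]CCCCCCCCCCCCCCc1cc(Br)cc(OC)c1.c1cc[cH-]c1.c1cc[cH-]c1 | intermediate
12 | 1-bromo-3-(14-iodotetradecyl)-5-methoxybenzene | ICCCCCCCCCCCCCCc1cc(Br)cc(OC)c1 | intermediate
13 | 1-bromo-3-(hexadec-15-ynyl)-5-methoxybenzene | C#CCCCCCCCCCCCCCCc1cc(Br)cc(OC)c1 | intermediate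
14 | tricarbonylchromium complex of 15, Cr(CO)3 bound η6 to ring B | COc1cc(OC)c(O)c(c1)CCCCCCCCCCCCCCc1cc(Br)cc(OC)c1.O=C=[Cr](=C=O)=C=O | intermediate
15 | 2-[14-(3-bromo-5-methoxyphenyl)tetradecyl]-4,6-dimethoxyphenol | COc1cc(OC)c(O)c(c1)CCCCCCCCCCCCCCc1cc(Br)cc(OC)c1 | intermediate
16 | tri-O-methyl ether of the target: 20-membered diaryl ether macrocycle, ether oxygen joining B1 to ring A, (CH2)14 chain from ring A to B6, OMe on ring A and on B2 and B4 | COc1cc2cc(c1)Oc1c(OC)cc(OC)cc1CCCCCCCCCCCCCC2 | intermediate
17 | CNP0173380.0: the same macrocycle with free OH on ring A and on B2 and B4 | Oc1cc2cc(c1)Oc1c(O)cc(O)cc1CCCCCCCCCCCCCC2 | target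

Total step count: 8. Longest linear sequence: 6 steps (steps 3, 4, 5, 6, 7, 8).

Steps most likely to fail

Step 6. The β-methoxy donor makes the carbene a vinylogous ester, so CO loss and CO insertion may be slow. Cyclisation without CO, a second alkyne insertion or thermal decay of the carbene could then compete, and the electron-rich phenol could over-oxidise during decomplexation. The fallback builds the B1 hydroxyl by formylation and oxygen insertion instead, setting out from 10 and returning at 15. Alkene 10 is hydroborated with 9-BBN-H to 9-[14-(3-bromo-5-methoxyphenyl)tetradecyl]-9-borabicyclo[3.3.1]nonane F1. This is coupled at room temperature with commercial 1-iodo-3,5-dimethoxybenzene (PdCl2(dppf), aq NaOH), again at C–I only, to give 1-bromo-3-[14-(3,5-dimethoxyphenyl)tetradecyl]-5-methoxybenzene F2. Vilsmeier–Haack formylation (POCl3, DMF) should touch only the dimethoxy ring, ortho to the chain and para to a methoxy group, giving 2-[14-(3-bromo-5-methoxyphenyl)tetradecyl]-4,6-dimethoxybenzaldehyde F3. Baeyer–Villiger oxidation with mCPBA then gives 2-[14-(3-bromo-5-methoxyphenyl)tetradecyl]-4,6-dimethoxyphenyl formate F4, and K2CO3 in MeOH releases 15.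

Step 7. A phenoxide flanked by two ortho substituents cyclises slowly, so intermolecular etherification to oligomers, reductive loss of bromine and oxidation of the phenoxide may take over. The fallback makes the ether bond intermolecularly at high concentration and closes the ring at a remote C=C bond, setting out from 6 and 8 and returning at 16. Commercial deca-1,9-diene is mono-hydroborated to 9-(dec-9-enyl)-9-borabicyclo[3.3.1]nonane F5 and coupled with 8 as in step 3 to give 1-bromo-3-(dec-9-enyl)-5-methoxybenzene F6. Complex 6 and commercial oct-1-en-7-yne, under the conditions of step 6, give the tricarbonylchromium complex of 2-(hex-5-enyl)-4,6-dimethoxyphenol F7 and, after air, 2-(hex-5-enyl)-4,6-dimethoxyphenol F8. CuI, picolinic acid and K3PO4 in DMSO at 0.5 M with excess F6 then give 1-(dec-9-enyl)-3-[2-(hex-5-enyl)-4,6-dimethoxyphenoxy]-5-methoxybenzene F9. Ring-closing metathesis with second-generation Grubbs catalyst (CH2Cl2, 40 °C, 1 mM) should give the macrocyclic alkene F10, expected as an E/Z mixture, and hydrogenation (H2, Pd/C, EtOAc) gives 16.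

Step 2. Silicon may not leave cleanly, methoxide may degrade the carbene complex instead of adding at the β-carbon, or a second methanol may add to give the acetal. The fallback brings in the three-carbon unit with its β-methoxy group and E geometry already in place, setting out from 1 and returning at 6. Commercial methyl (E)-3-methoxyacrylate is saponified (LiOH, then acid) to (E)-3-methoxyacrylic acid F11 and converted with oxalyl chloride into (E)-3-methoxyacryloyl chloride F12. Cr(CO)6 is reduced with sodium naphthalenide in THF to disodium pentacarbonylchromate F13. This is acylated by F12 at −78 °C to sodium pentacarbonyl[(E)-3-methoxy-1-oxidoprop-2-enylidene]chromate F14, and O-methylation with Me3OBF4 gives 6.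

Further compounds
F1 | step 6 | 9-[14-(3-bromo-5-methoxyphenyl)tetradecyl]-9-borabicyclo[3.3.1]nonane | COc1cc(Br)cc(CCCCCCCCCCCCCCB2C3CCCC2CCC3)c1
F2 | step 6 | 1-bromo-3-[14-(3,5-dimethoxyphenyl)tetradecyl]-5-methoxybenzene | COc1cc(OC)cc(CCCCCCCCCCCCCCc2cc(Br)cc(OC)c2)c1
F3 | step 6 | 2-[14-(3-bromo-5-methoxyphenyl)tetradecyl]-4,6-dimethoxybenzaldehyde | COc1cc(OC)c(C=O)c(c1)CCCCCCCCCCCCCCc1cc(Br)cc(OC)c1
F4 | step 6 | 2-[14-(3-bromo-5-methoxyphenyl)tetradecyl]-4,6-dimethoxyphenyl formate | COc1cc(OC)c(OC=O)c(c1)CCCCCCCCCCCCCCc1cc(Br)cc(OC)c1
F5 | step 7 | 9-(dec-9-enyl)-9-borabicyclo[3.3.1]nonane | C=CCCCCCCCCB1C2CCCC1CCC2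
F6 | step 7 | 1-bromo-3-(dec-9-enyl)-5-methoxybenzene | C=CCCCCCCCCc1cc(Br)cc(OC)c1
F7 | step 7 | tricarbonylchromium complex of 2-(hex-5-enyl)-4,6-dimethoxyphenol | C=CCCCCc1cc(OC)cc(OC)c1O.O=C=[Cr](=C=O)=C=O
F8 | step 7 | 2-(hex-5-enyl)-4,6-dimethoxyphenol | C=CCCCCc1cc(OC)cc(OC)c1O
F9 | step 7 | 1-(dec-9-enyl)-3-[2-(hex-5-enyl)-4,6-dimethoxyphenoxy]-5-methoxybenzene | C=CCCCCc1cc(OC)cc(OC)c1Oc1cc(OC)cc(CCCCCCCCC=C)c1
F10 | step 7 | macrocyclic alkene: 16 with a C=C between the fifth and sixth chain carbons counted from B6 | COc1cc2cc(c1)Oc1c(OC)cc(OC)cc1CCCCC=CCCCCCCCC2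
F11 | step 2 | (E)-3-methoxyacrylic acid | CO/C=C/C(=O)O
F12 | step 2 | (E)-3-methoxyacryloyl chloride | CO/C=C/C(=O)Cl
F13 | step 2 | disodium pentacarbonylchromate Na2Cr(CO)5 | [Na+].[Na+].O=C=[Cr-2](=C=O)(=C=O)(=C=O)=C=O
F14 | step 2 | sodium pentacarbonyl[(E)-3-methoxy-1-oxidoprop-2-enylidene]chromate | [Na+].[O-]C(/C=C/OC)=[Cr](=C=O)(=C=O)(=C=O)(=C=O)=C=O
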